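If G stood at saturation from the first second, the flask would be one pseudo-first-order decay, so begin there and add what the flask really has.

| flask | X | L | temperature | time |
|---|---|---|---|---|
| spring | 1.5 M | 200 mM (held) | 20 °C | 12 min |
| midnight | 1.5 M | 200 mM (held) | 45 °C | 12 min |

    X.G → Z (k1 = 2.2 × 10⁻⁶ s⁻¹, Ea1 = 111 kJ mol⁻¹)
    X + G → D (k2 = 0.0045 M⁻¹ s⁻¹, Ea2 = 49.0 kJ mol⁻¹)
    Q ⇌ X.G, rate k3*(cs3 - [X.G]) while solid is left; crystals form when [X.G] > cs3 (cs3 = 0.86 M, k3 = 0.35 s⁻¹)
    L ⇌ G, rate k4*(csat - [G]) (k4 = 0.0093 s⁻¹, csat = 200 mM)
    X + G → J (k5 = 0.023 M⁻¹ s⁻¹, Ea5 = 66.0 kJ mol⁻¹)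
    X + G → X.G (k6 = 0.0099 M⁻¹ s⁻¹, Ea6 = 48.0 kJ mol⁻¹)
    (constants at 20 °C)

- for X.G the Q are counted in
- as a solid, counted per litre of solution: Q
- at the start none of G is dissolved
- all constants are for 20 °C and move with temperature by the activation energies

1. which of these there is most of at the end, counted by the X in it, spring (X.G / D / X / J)
2. which of these there is most of at the end, counted by the X in it, midnight (X.G / D / X / J)
3. amount of the one of these that there is most of at the end, in percent of the X charged, spring
4. amount of the one of these that there is most of at the end, in percent of the X charged, midnight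

Take X + G → J by itself in spring, with G held at saturation. X then has a half-life of 2.51 min, and 3.64% of it stays at the end.

Now add the gas step. G starts at nothing and enters at k4 times the gap to saturation, so delivery is at most 0.112 M min⁻¹. Reckon with the gas time, the time that full delivery needs to bring in one G per X charged: 13.4 min. The transfer is given no activation energy, so both flasks share this value, and 12 min is 89.3% of it. That caps conversion at this figure.

Next add the other two steps that use G, giving a summed constant of 0.0374 M⁻¹ s⁻¹ in spring. At the full charge of X, G relaxes in 15.3 s, far faster than the run, so take uptake equal to consumption. Delivery is then the fraction kX/(k4 + kX) of full, with k the summed constant. At X of half the charge, this is 75.1%. My reckoning for spring therefore gives a conversion of 67.0%, and J takes the selectivity share 61.5%, which gives 41.2% against 33.0% of X left.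

At midnight k5 becomes 0.193 M⁻¹ s⁻¹ and the summed constant 0.261 M⁻¹ s⁻¹. The fraction rises to 95.5% and the share to 73.9%, so J reaches 63.0%. I commit to J in both flasks.

The forecast, holding that “G uptake from the gas limits the overall rate”, names J at 40.5% in spring and J at 61.5% at midnight, each below my figure for that flask .

The simulation gives J at 41.1% in spring, with X at 33.2%, and J at 61.6% at midnight. In spring G is made 1.03 times as fast as it is used at 5.66 min, and X has lost 66.8% by the end, against 83.4% at midnight, with the gas time's cap at 89.3%.

Read spring earlier, at 8.0 min. The gas time gives a conversion of 44.7% at that reading, so the reckoning leaves 55.3% of X, more than the 27.5% of J. The computed flask holds 53.8% of X and 28.4% of J, and the two draw level at 11.0 min.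

The numbers of this flask are invented; the rest is arithmetic.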